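**Retrosynthetic overview**

- The target is a 1,2,3-trisubstituted benzene: C1 carries the henicosyl ester, and C2 and C3 carry the two hydroxyls. No ring is formed in the route; the benzene ring is bought as 2,6-dibromophenol.
- The C3 hydroxyl is traced back to a C3–B bond and then to a C3–SiMe3 group (ipso-borodesilylation, then oxidation).
- The C1–C(=O) bond and the C2–O bond are made together by insertion of 3-(trimethylsilyl)benzyne into the C–O bond of potassium henicosyl carbonate. The SiMe3 group at C3 steers the addition.
- The aryne comes from the symmetrical 2,6-bis(trimethylsilyl)phenyl triflate, made from 2,6-dibromophenol by two rounds of bromine–lithium exchange and O-to-C silyl shift. The carbonate salt comes from henicosan-1-ol, KH and CO2.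

Key step: step 5

Assumption: potassium henicosyl carbonate 11 is taken to keep its CO2 in a dry, closed vessel at room temperature, and it is used in excess.

**Route**

Step 1
Reactants: 1 2,6-dibromophenol; 2 chlorotrimethylsilane
Product: 3 (2,6-dibromophenoxy)trimethylsilane
Conditions: Et3N, CH2Cl2, 0 °C to rt; filtration, concentration
Reagents that add atoms: none
Why: O-silylation of a phenol with a chlorosilane and an amine base is routine, and the two ortho bromines do not block the oxygen.

Step 2
Reactants: 3 (2,6-dibromophenoxy)trimethylsilane; 2 chlorotrimethylsilane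
Product: 5 (2-bromo-6-(trimethylsilyl)phenoxy)trimethylsilane, via lithium 2-bromo-6-(trimethylsilyl)phenoxide 4 (not isolated)
Conditions: n-BuLi (1.05 equiv), THF, −78 °C; then 2, −78 °C to rt; non-aqueous work-up, distillation
Reagents that add atoms: n-butyllithium, CCCC[Li] (supplies only the lithium of intermediate 4)
Why: Bromine–lithium exchange gives an ortho-lithiated aryl silyl ether that undergoes the 1,3 O-to-C silyl shift (retro-Brook rearrangement) to phenoxide 4, whose oxygen is then silylated again by 2.

Step 3
Reactants: 5 (2-bromo-6-(trimethylsilyl)phenoxy)trimethylsilane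
Product: 7 2,6-bis(trimethylsilyl)phenyl trifluoromethanesulfonate, via lithium 2,6-bis(trimethylsilyl)phenoxide 6 (not isolated)
Conditions: n-BuLi, THF, −100 to −78 °C; then Tf2O, −100 °C to rt; aq. NaHCO3
Reagents that add atoms: trifluoromethanesulfonic anhydride, O=S(=O)(OS(=O)(=O)C(F)(F)F)C(F)(F)F; n-butyllithium, CCCC[Li] (supplies only the lithium of intermediate 6)
Why: A second bromine–lithium exchange and retro-Brook rearrangement place the second SiMe3 group on carbon, and the hindered lithium phenoxide 6 is O-sulfonylated by Tf2O at low temperature before the anhydride can attack THF.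

Step 4
Reactants: 8 henicosan-1-ol; 9 carbon dioxide
Product: 11 potassium henicosyl carbonate, via potassium henicosan-1-olate 10 (not isolated)
Conditions: KH (1.0 equiv), THF, 0 to 45 °C; then dry CO2 (1 atm), rt; volatiles removed in vacuo, solid stored under Ar
Reagents that add atoms: potassium hydride, [KH]
Why: Deprotonation of a primary alcohol by KH is irreversible, and alkoxides take up CO2 at oxygen to give stable monoalkyl carbonate salts (alkoxide carboxylation).

Step 5
Reactants: 7 2,6-bis(trimethylsilyl)phenyl trifluoromethanesulfonate; 11 potassium henicosyl carbonate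
Product: 14 henicosyl 2-hydroxy-3-(trimethylsilyl)benzoate, via 3-(trimethylsilyl)benzyne 12 (not isolated), via potassium 2-(henicosyloxycarbonyl)-6-(trimethylsilyl)phenoxide 13 (not isolated)
Conditions: 11 (2.5 equiv), CsF (2 equiv, flame-dried), 18-crown-6, THF, rt, closed vessel under Ar, slow addition of 7; then 1 M HCl
Reagents that add atoms: none
Why: Proposed new method: fluoride attacks one silicon of the symmetrical triflate 7 and triflate leaves, so either silyl group gives the same aryne 12; a carbonate oxygen of 11 then adds to the aryne carbon next to the C–Si carbon, and the aryl anion formed at the remote carbon attacks the carbonyl of the aryl henicosyl carbonate it now carries, passing through a four-membered tetrahedral alkoxide that opens at its ring C–O bond to phenoxide 13 and the henicosyl ester. The closest known reaction types are the fluoride-induced insertion of arynes into the C–O bond of carboxylic acids to give ortho-hydroxyaryl ketones, the aryne–amine–CO2 three-component coupling, and, for the second half, the anionic ortho-Fries shift of ortho-metalated aryl carbonates and carbamates. No ring survives in the product (the four-membered ring is a transient, closed by 4-exo-trig attack and reopened at once), and no stereocenter is formed. The step needs oxygen attack at the aryne carbon beside silicon, and this is secured by the electropositive SiMe3 group, which widens the internal angle at that carbon and makes it the electrophilic terminus, while the small size of SiMe3 and of the oxygen nucleophile keeps steric repulsion from reversing the preference. It also needs the aryl anion to find only the internal carbonyl, which the aprotic, CO2-free closed system provides, and slow addition of 7 to an excess of 11 keeps the hindered, chelated product phenoxide 13 from competing for the aryne.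

Step 6
Reactants: 14 henicosyl 2-hydroxy-3-(trimethylsilyl)benzoate
Product: 16 [3-(henicosyloxycarbonyl)-2-hydroxyphenyl]boronic acid, via henicosyl 3-(dibromoboryl)-2-(dibromoboryloxy)benzoate 15 (not isolated)
Conditions: BBr3 (3 equiv), 2,6-di-tert-butyl-4-methylpyridine, CH2Cl2, −78 °C to rt; volatiles removed in vacuo; then THF/H2O, 0 °C; used crude
Reagents that add atoms: boron tribromide, BrB(Br)Br; water, O
Why: In this electrophilic ipso-borodesilylation BBr3 attacks the silicon-bearing carbon, which is ortho to the boron-bound phenol oxygen and gives a β-silyl-stabilised cation, and loss of Me3SiBr leaves the aryl–BBr2 unit, while the hindered pyridine takes up the HBr from O-boration so that protodesilylation is held back and the ester, tied into a boron chelate at low temperature, is not cleaved.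

Step 7
Reactants: 16 [3-(henicosyloxycarbonyl)-2-hydroxyphenyl]boronic acid
Product: 17 henicosyl 2,3-dihydroxybenzoate (the target)
Conditions: 30% aq. H2O2, NaHCO3, THF/H2O, 0 °C; then aq. Na2S2O3, dilute HCl
Reagents that add atoms: hydrogen peroxide, OO
Why: Hydroperoxide adds to boron and the aryl group shifts from boron to oxygen (boronic acid oxidation), and the bicarbonate buffer at 0 °C should leave the ester and the electron-poor catechol intact.

**Compound list**

1 | 2,6-dibromophenol | Oc1c(Br)cccc1Br | starting material
2 | chlorotrimethylsilane | C[Si](C)(C)Cl | starting material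
3 | (2,6-dibromophenoxy)trimethylsilane | C[Si](C)(C)Oc1c(Br)cccc1Br | intermediate
4 | lithium 2-bromo-6-(trimethylsilyl)phenoxide | [Li+].[O-]c1c(Br)cccc1[Si](C)(C)C | intermediate
5 | (2-bromo-6-(trimethylsilyl)phenoxy)trimethylsilane | C[Si](C)(C)Oc1c(Br)cccc1[Si](C)(C)C | intermediate
6 | lithium 2,6-bis(trimethylsilyl)phenoxide | [Li+].[O-]c1c([Si](C)(C)C)cccc1[Si](C)(C)C | intermediate
7 | 2,6-bis(trimethylsilyl)phenyl trifluoromethanesulfonate | C[Si](C)(C)c1cccc([Si](C)(C)C)c1OS(=O)(=O)C(F)(F)F | intermediate
8 | henicosan-1-ol | CCCCCCCCCCCCCCCCCCCCCO | starting material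
9 | carbon dioxide | O=C=O | starting material
10 | potassium henicosan-1-olate | CCCCCCCCCCCCCCCCCCCCC[O-].[K+] | intermediate
11 | potassium henicosyl carbonate | CCCCCCCCCCCCCCCCCCCCCOC(=O)[O-].[K+] | intermediate
12 | 3-(trimethylsilyl)benzyne | C[Si](C)(C)C1=CC=CC#C1 | intermediate
13 | potassium 2-(henicosyloxycarbonyl)-6-(trimethylsilyl)phenoxide | CCCCCCCCCCCCCCCCCCCCCOC(=O)c1cccc([Si](C)(C)C)c1[O-].[K+] | intermediate
14 | henicosyl 2-hydroxy-3-(trimethylsilyl)benzoate | CCCCCCCCCCCCCCCCCCCCCOC(=O)c1cccc([Si](C)(C)C)c1O | intermediate
15 | henicosyl 3-(dibromoboryl)-2-(dibromoboryloxy)benzoate | CCCCCCCCCCCCCCCCCCCCCOC(=O)c1cccc(B(Br)Br)c1OB(Br)Br | intermediate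
16 | [3-(henicosyloxycarbonyl)-2-hydroxyphenyl]boronic acid | CCCCCCCCCCCCCCCCCCCCCOC(=O)c1cccc(B(O)O)c1O | intermediate
17 | henicosyl 2,3-dihydroxybenzoate | CCCCCCCCCCCCCCCCCCCCCOC(=O)c1cccc(O)c1O | target

**Step count**

Total: 7 steps. Longest linear sequence: 6 steps (steps 1, 2, 3, 5, 6, 7 from 2,6-dibromophenol); step 4 is a one-step branch.

**Steps most likely to fail**

1. Step 5. The aryl anion may be protonated before the acyl shift, leaving an aryl henicosyl carbonate. The salt may shed CO2, so that alkoxide adds to the aryne. Oxygen may add at the remote aryne carbon. The product phenoxide may be arylated by a second aryne. Fallback by known chemistry, setting out from 3: bromine–lithium exchange and retro-Brook shift as in step 2 (n-BuLi, THF, −78 °C), quenched with aqueous NH4Cl instead of the chlorosilane, should give 2-bromo-6-(trimethylsilyl)phenol F1. Palladium-catalysed alkoxycarbonylation of F1 with henicosan-1-ol 8 under CO (1 atm) with Pd(OAc)2, Xantphos and Et3N in toluene at 100 °C should then give the salicylate, returning to the route at 14.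

2. Step 6. The acid released on O-boration may protodesilylate the ring, BBr3 may cleave the ester on warming, or the boron-chelated ring may be too electron-poor for ipso attack. Fallback, setting out from 14: ipso-iododesilylation with ICl (1.0 equiv, CH2Cl2, −78 to 0 °C) should give henicosyl 2-hydroxy-3-iodobenzoate F2. Miyaura borylation (bis(pinacolato)diboron, PdCl2(dppf), KOAc, dioxane, 80 °C) should give henicosyl 2-hydroxy-3-(4,4,5,5-tetramethyl-1,3,2-dioxaborolan-2-yl)benzoate F3. Oxidation of F3 under the conditions of step 7 returns to the route at 17.

3. Step 3. The silyl shift may be incomplete, or sulfonylation of the doubly flanked phenoxide may be slow enough for Tf2O to be consumed by THF. Fallback, setting out from 5: the exchange and silyl shift are run as before but quenched with aqueous NH4Cl, which should give 2,6-bis(trimethylsilyl)phenol F4, purified by chromatography. The free phenol is then triflated in a separate operation in a non-ethereal medium (Tf2O, pyridine, CH2Cl2, 0 °C), returning to the route at 7.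

**Further compounds**

F1 | step 5 | 2-bromo-6-(trimethylsilyl)phenol | Oc1c(Br)cccc1[Si](C)(C)C
F2 | step 6 | henicosyl 2-hydroxy-3-iodobenzoate | CCCCCCCCCCCCCCCCCCCCCOC(=O)c1cccc(I)c1O
F3 | step 6 | henicosyl 2-hydroxy-3-(4,4,5,5-tetramethyl-1,3,2-dioxaborolan-2-yl)benzoate | CCCCCCCCCCCCCCCCCCCCCOC(=O)c1cccc(B2OC(C)(C)C(C)(C)O2)c1O
F4 | step 3 | 2,6-bis(trimethylsilyl)phenol | C[Si](C)(C)c1cccc([Si](C)(C)C)c1O
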